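**Retrosynthetic overview**
1. Target ⇐ triacetylation/deprotection ⇐ C14 ketone reduction (inverts C14) ⇐ bicyclic 14β-alcohol 27.
2. Key step: 27 ⇐ Ti(III) transannular epoxide–olefin radical cyclization of the 14-membered epoxy macrocycle 25. One C1–C10 bond turns the macrocycle into the cyclohexane and the cyclodecene together and sets C1, C10 and the exocyclic methylene.
3. 25 ⇐ B-alkyl Suzuki macrocyclization (C4–C5) ⇐ Sharpless epoxidation/kinetic resolution (C2, C1, C14) ⇐ vinyl addition ⇐ SeO2 oxidation of a geranyl terminus.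
4. Lactone half ⇐ C-acylation of an (R)-β-methylbutyrolactone enolate with a geranoyl donor (C8), Felkin reduction (C9), propynyl addition/Noyori reduction (C7), Red-Al/I2 (Z-C5=C6), oxidative lactonization.
5. Ring order: γ-lactone → 14-membered carbocycle → six- and ten-membered rings in one operation.

Assumption: atom labels C1–C20 are the briarane numbering of the target (C1 quaternary, C2/C9/C14 acetoxy carbons, C7/C8 lactone fusion, C17 lactone α-carbon, C19 lactone carbonyl, C11=C20 exocyclic methylene, C5=C6 ring alkene).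
Assumption: in step 8 the catalyst antipode written is the one taken to give the stated configuration; the mirror-image ligand is used if the sense proves opposite.

**Step 1**
Reactants: 1 4-methylfuran-2(5H)-one
Product: 2 (R)-4-methyloxolan-2-one
Conditions: H2 (50 atm), Ru(OAc)2(BINAP) (0.5 mol%, used as whichever enantiomer delivers (R)-2), MeOH, 50 °C
Reagents that add atoms: none
Why: Noyori–Takaya Ru–BINAP asymmetric hydrogenation of a β-substituted butenolide, in which the catalyst picks the alkene face and so sets the methyl-bearing carbon that becomes C17.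

**Step 2**
Reactants: 2 (R)-4-methyloxolan-2-one
Product: 4 (3R,4S)-4-methyl-3-(triethylsilyloxy)oxolan-2-one, via silyl ketene acetal 3 (not isolated)
Conditions: LDA, THF, −78 °C; Et3SiCl; then m-CPBA, hexane, −15 °C to rt
Reagents that add atoms: chlorotriethylsilane CC[Si](Cl)(CC)CC; m-CPBA OOC(=O)c1cccc(Cl)c1
Why: Rubottom oxidation of the ketene silyl acetal with 1,4-silyl shift gives the α-silyloxy lactone, the peracid attacking anti to the ring methyl (this α-centre is erased again in step 4).

**Step 3**
Reactants: 5 geraniol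
Product: 6 (2E)-geranic acid
Conditions: TEMPO (0.2 equiv), PhI(OAc)2 (2.2 equiv), MeCN–H2O 1:1, rt
Reagents that add atoms: water O
Why: TEMPO/PhI(OAc)2 oxidation in aqueous acetonitrile takes the primary allylic alcohol through the aldehyde hydrate to the acid without moving the E double bond.

**Step 4**
Reactants: 4 (3R,4S)-4-methyl-3-(triethylsilyloxy)oxolan-2-one; 6 (2E)-geranic acid
Product: 9 (3R,4S)-3-geranoyl-4-methyl-3-(triethylsilyloxy)oxolan-2-one, via N-geranoylimidazole 7 (not isolated), via lithium enolate 8 (not isolated)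
Conditions: 6, CDI, THF, rt (gives 7); 4, LDA, THF, −78 °C (gives 8); add 7 to 8, −78 to −40 °C; NH4Cl
Reagents that add atoms: none
Why: Claisen-type C-acylation of the lactone lithium enolate by the acyl imidazole, the acyl group entering the enolate face anti to the neighbouring methyl, which creates the quaternary carbon C8 with the C8/C17 relationship of the target.

**Step 5**
Reactants: 9 keto lactone
Product: 10 (9R)-allylic alcohol (8,9-erythro)
Conditions: NaBH4, CeCl3·7H2O, MeOH, −78 °C
Reagents that add atoms: none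
Why: Luche 1,2-reduction under Felkin–Anh control, hydride adding anti to the C8 silyloxy group with the enone carbonyl turned away from the lactone carbonyl, which gives the (9R) alcohol.

**Step 6**
Reactants: 10 (9R)-allylic alcohol
Product: 12 C8,C9-acetonide lactone, via diol 11 (not isolated)
Conditions: HF·pyridine, pyridine, THF, 0 °C; then 2,2-dimethoxypropane, PPTS (cat.), CH2Cl2, rt
Reagents that add atoms: 2,2-dimethoxypropane COC(C)(C)OC
Why: fluoride desilylation followed by acid-catalysed acetalization ties O8 and O9 into a dioxolane, which keeps O9 out of the later lactonization and rules out silyl migration, with no stereocentre touched.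

**Step 7**
Reactants: 12 C8,C9-acetonide lactone
Product: 13 C7 propynyl ketone with free C19 carbinol
Conditions: 1-propynyllithium (1.5 equiv), THF, −78 to −40 °C; NH4Cl
Reagents that add atoms: 1-propynyllithium [Li]C#CC
Why: single addition of an alkynyllithium to the γ-lactone (the lithium hemiketal is stable at low temperature) opens the ring to the ynone, which equilibrates with its lactol, and frees the C19 carbinol.

**Step 8**
Reactants: 13 C7 propynyl ketone
Product: 14 (7S)-propargylic alcohol
Conditions: RuCl[(R,R)-TsDPEN](p-cymene) (3 mol%), HCO2H–Et3N 5:2, CH2Cl2, rt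
Reagents that add atoms: none
Why: Noyori asymmetric transfer hydrogenation of an ynone, in which the catalyst and not the substrate selects the carbonyl face with the alkyne as the π-substituent, sets C7.

**Step 9**
Reactants: 14 (7S)-propargylic alcohol
Product: 16 (Z)-vinyl iodide diol, via cyclic alkenylalanate 15 (not isolated)
Conditions: Red-Al (4 equiv), THF, 0 °C to rt; then I2, THF, −78 °C
Reagents that add atoms: iodine II
Why: hydroxyl-directed trans-hydroalumination of the propargylic alcohol and iodinolysis with retention give the (Z)-γ-iodo allylic alcohol, which fixes the C5=C6 geometry (iodine, later C4, cis to C7).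

**Step 10**
Reactants: 16 (Z)-vinyl iodide diol
Product: 18 iodo butanolide (7,19-olide), via lactol 17 (not isolated)
Conditions: TEMPO (0.2 equiv), PhI(OAc)2 (2.5 equiv), CH2Cl2, rt
Reagents that add atoms: none
Why: TEMPO/PhI(OAc)2 oxidative lactonization, in which the primary alcohol is oxidized first, the aldehyde is trapped by the C7 hydroxyl as a lactol and oxidized on to the γ-lactone, O9 being locked in the acetonide so that only the 7,19-olide can form.

**Step 11**
Reactants: 18 iodo butanolide
Product: 20 (E)-enal (C2 aldehyde), via allylic alcohol 19 (not isolated)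
Conditions: SeO2 (0.3 equiv), t-BuOOH, salicylic acid (cat.), CH2Cl2, rt; then MnO2, CH2Cl2, rt
Reagents that add atoms: tert-butyl hydroperoxide CC(C)(C)OO
Why: Sharpless SeO2/t-BuOOH allylic oxidation (ene reaction then [2,3]-shift) picks the E-methyl of the terminal and most electron-rich trisubstituted alkene, and MnO2 takes the allylic alcohol to the enal with the E geometry kept.

**Step 12**
Reactants: 20 (E)-enal
Product: 21 dienol as a 1:1 mixture of C2 epimers
Conditions: vinylmagnesium bromide (1.2 equiv), THF, −78 °C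
Reagents that add atoms: vinylmagnesium bromide C=C[Mg]Br
Why: Grignard 1,2-addition to the enal is far faster than attack on the lactone or the vinyl iodide, and the unselective C2 centre is sorted in step 13.

**Step 13**
Reactants: 21 dienol (C2 epimers)
Product: 22 (2R)-epoxy alcohol (erythro; 1R,14R epoxide)
Conditions: Ti(OiPr)4 (10 mol%), D-(−)-diisopropyl tartrate (12 mol%), t-BuOOH (0.6 equiv), 4 Å MS, CH2Cl2, −20 °C
Reagents that add atoms: tert-butyl hydroperoxide CC(C)(C)OO
Why: Sharpless asymmetric epoxidation run as a kinetic resolution, in which only the (2R) epimer is matched with the D-tartrate catalyst and is epoxidized at the trisubstituted C1=C14 alkene to the erythro epoxy alcohol (sets C1 and C14), the (2S) epimer being left and removed by chromatography (yield at most 50%).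

**Step 14**
Reactants: 22 (2R)-epoxy alcohol
Product: 23 C2 TBS ether
Conditions: TBSOTf, 2,6-lutidine, CH2Cl2, −78 °C
Reagents that add atoms: tert-butyldimethylsilyl triflate CC(C)(C)[Si](C)(C)OS(=O)(=O)C(F)(F)F
Why: low-temperature silylation caps the hydroxyl next to the epoxide, which would otherwise divert the Ti(III) step, and leaves the epoxide intact.

**Step 15**
Reactants: 23 C2 TBS ether
Product: 25 14-membered epoxy macrocycle, via B-alkyl-9-BBN 24 (not isolated)
Conditions: 9-BBN-H, THF, rt; then Pd(dppf)Cl2 (20 mol%), AsPh3, Cs2CO3, DMF–THF–H2O, rt, slow addition (final 1 mM)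
Reagents that add atoms: none
Why: B-alkyl Suzuki–Miyaura macrocyclization, in which 9-BBN hydroborates only the monosubstituted vinyl group and the sp3–sp2 coupling with the vinyl iodide goes with retention, closes the 14-membered ring with the Z C5=C6 alkene.

**Step 16**
Reactants: 25 14-membered epoxy macrocycle
Product: 27 bicyclic 14β-alcohol (14-epi), via trimethylsilyl ether 26 (not isolated)
Conditions: Cp2TiCl2 (0.3 equiv), Mn dust (8 equiv), Me3SiCl (4 equiv), 2,4,6-collidine (7 equiv), THF (3 mM), rt; then 1 M HCl, THF, 0 °C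
Reagents that add atoms: none
Why: Proposed new method: Cp2TiCl opens the trisubstituted epoxide homolytically to the C14-titanoxy C1 tertiary radical, which adds across the ring 6-endo to C10 of the E C10=C11 alkene through a chair (OTi, the C2 arm and the C9 arm equatorial, C15 axial) so that C1 and C10 are set with the trans ring fusion, and the C11 radical is trapped by a second Ti(III) and loses a methyl β-hydrogen to give the exocyclic methylene; the closest known chemistry is the Cp2TiCl epoxypolyene cyclization and its transannular version on epoxygermacrolides, extended here to a 14-membered ring that collapses to the six- and ten-membered carbocycles in one operation.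

**Step 17**
Reactants: 27 bicyclic 14β-alcohol
Product: 28 C14 ketone
Conditions: Dess–Martin periodinane, NaHCO3, CH2Cl2, rt
Reagents that add atoms: none
Why: Dess–Martin oxidation of the only free hydroxyl removes the C14 centre, which the epoxide route delivers equatorial and therefore epimeric to the target.

**Step 18**
Reactants: 28 C14 ketone
Product: 29 14α-alcohol
Conditions: K-Selectride, THF, −78 °C; NH4Cl
Reagents that add atoms: none
Why: the bulky trialkylborohydride attacks the cyclohexanone from the equatorial direction and gives the axial 14α-alcohol of the target, the lactone being untouched at −78 °C.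

**Step 19**
Reactants: 29 14α-alcohol
Product: 31 CNP0187723.2, via tetraol 30 (not isolated)
Conditions: aq. HF (48%), MeCN, 0 °C to rt; neutralise (NaHCO3), concentrate; then Ac2O, pyridine, DMAP (cat.), CH2Cl2, 0 °C to rt
Reagents that add atoms: acetic anhydride CC(=O)OC(C)=O
Why: acidic fluoride removes the TBS ether and the isopropylidene acetal, and esterification then acetylates the three secondary hydroxyls (C2, C9, C14) while the hindered tertiary 8-OH stays free.

**Compound list**

1 | 4-methylfuran-2(5H)-one | CC1=CC(=O)OC1 | starting material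
2 | (R)-4-methyloxolan-2-one | O=C1C[C@@H](C)CO1 | intermediate
3 | (R)-triethyl[(4-methyl-4,5-dihydrofuran-2-yl)oxy]silane (silyl ketene acetal) | C[C@H]1COC(O[Si](CC)(CC)CC)=C1 | intermediate
4 | (3R,4S)-4-methyl-3-(triethylsilyloxy)oxolan-2-one | O=C1[C@H](O[Si](CC)(CC)CC)[C@@H](C)CO1 | intermediate
5 | geraniol | CC(C)=CCC/C(C)=C/CO | starting material
6 | (2E)-geranic acid | CC(C)=CCC/C(C)=C/C(=O)O | intermediate
7 | N-geranoylimidazole | CC(C)=CCC/C(C)=C/C(=O)n1ccnc1 | intermediate
8 | lithium enolate of 4 | [Li]OC1=C(O[Si](CC)(CC)CC)[C@@H](C)CO1 | intermediate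
9 | (3R,4S)-3-[(2E)-3,7-dimethylocta-2,6-dienoyl]-4-methyl-3-(triethylsilyloxy)oxolan-2-one (C9 ketone; acyl trans to methyl) | CC(C)=CCC/C(C)=C/C(=O)[C@]1(O[Si](CC)(CC)CC)[C@@H](C)COC1=O | intermediate
10 | (3R,4S)-3-[(1R,2E)-1-hydroxy-3,7-dimethylocta-2,6-dienyl]-4-methyl-3-(triethylsilyloxy)oxolan-2-one | CC(C)=CCC/C(C)=C/[C@@H](O)[C@]1(O[Si](CC)(CC)CC)[C@@H](C)COC1=O | intermediate
11 | C8,C9 diol of 10 (silyl group removed) | CC(C)=CCC/C(C)=C/[C@@H](O)[C@]1(O)[C@@H](C)COC1=O | intermediate
12 | C8,C9-O-isopropylidene lactone (spiro dioxolane; C8, C9, C17 as in target) | CC(C)=CCC/C(C)=C/[C@H]1OC(C)(C)O[C@]12[C@@H](C)COC2=O | intermediate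
13 | C7 propynyl ketone with C19 CH2OH (ring-opened lactone) | CC(C)=CCC/C(C)=C/[C@H]1OC(C)(C)O[C@@]1([C@@H](C)CO)C(=O)C#CC | intermediate
14 | (7S)-propargylic alcohol, C19 CH2OH | CC(C)=CCC/C(C)=C/[C@H]1OC(C)(C)O[C@@]1([C@@H](C)CO)[C@@H](O)C#CC | intermediate
15 | cyclic sodium alkenylalanate (O7–Al–C5 five-membered ring; C19 alkoxide) | CC(C)=CCC/C(C)=C/[C@H]1OC(C)(C)O[C@@]1([C@@H](C)CO[Na])[C@H]2O[Al-](OCCOC)(OCCOC)C(C)=C2.[Na+] | intermediate
16 | (7S)-allylic alcohol with (Z)-C5 iodoalkene, C19 CH2OH | CC(C)=CCC/C(C)=C/[C@H]1OC(C)(C)O[C@@]1([C@@H](C)CO)[C@@H](O)/C=C(/C)I | intermediate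
17 | C19 lactol of 16 | CC(C)=CCC/C(C)=C/[C@H]1OC(C)(C)O[C@@]12[C@H](/C=C(/C)I)OC(O)[C@@H]2C | intermediate
18 | 7,19-olide (final γ-lactone) with (Z)-vinyl iodide side chain, acetonide and geranyl-type C9 chain | CC(C)=CCC/C(C)=C/[C@H]1OC(C)(C)O[C@@]12[C@H](/C=C(/C)I)OC(=O)[C@@H]2C | intermediate
19 | (E)-allylic alcohol at C2 (terminal E-methyl hydroxylated) | OC/C(C)=C/CC/C(C)=C/[C@H]1OC(C)(C)O[C@@]12[C@H](/C=C(/C)I)OC(=O)[C@@H]2C | intermediate
20 | (E)-enal at C2 | O=C/C(C)=C/CC/C(C)=C/[C@H]1OC(C)(C)O[C@@]12[C@H](/C=C(/C)I)OC(=O)[C@@H]2C | intermediate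
21 | C2 vinyl carbinol (dienol), both C2 epimers | C=CC(O)/C(C)=C/CC/C(C)=C/[C@H]1OC(C)(C)O[C@@]12[C@H](/C=C(/C)I)OC(=O)[C@@H]2C | intermediate
22 | (2R)-epoxy alcohol, trans C1–C14 epoxide (1R,14R), erythro | C=C[C@@H](O)[C@@]1(C)O[C@@H]1CC/C(C)=C/[C@H]2OC(C)(C)O[C@@]23[C@H](/C=C(/C)I)OC(=O)[C@@H]3C | intermediate
23 | C2 O-TBS ether of 22 | C=C[C@@H](O[Si](C)(C)C(C)(C)C)[C@@]1(C)O[C@@H]1CC/C(C)=C/[C@H]2OC(C)(C)O[C@@]23[C@H](/C=C(/C)I)OC(=O)[C@@H]3C | intermediate
24 | C4 B-alkyl-9-BBN adduct of 23 | B1(CC[C@@H](O[Si](C)(C)C(C)(C)C)[C@@]2(C)O[C@@H]2CC/C(C)=C/[C@H]3OC(C)(C)O[C@@]34[C@H](/C=C(/C)I)OC(=O)[C@@H]4C)C5CCCC1CCC5 | intermediate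
25 | 14-membered carbocycle: Z C5=C6, E C10=C11, trans C1–C14 epoxide, C2 OTBS, C8/C9 acetonide, fused 7,19-olide | C1/C(C)=C\[C@@H]2OC(=O)[C@H](C)[C@]23OC(C)(C)O[C@@H]3/C=C(C)/CC[C@H]4O[C@]4(C)[C@H](O[Si](C)(C)C(C)(C)C)C1 | intermediate
26 | C14 O-trimethylsilyl ether of 27 | C=C1CC[C@@H](O[Si](C)(C)C)[C@@]2(C)[C@H]1[C@H]3OC(C)(C)O[C@@]34[C@H](/C=C(/C)CC[C@H]2O[Si](C)(C)C(C)(C)C)OC(=O)[C@@H]4C | intermediate
27 | briarane bicycle with 14β-OH (14-epi), C2 OTBS, C8/C9 acetonide; other centres as in target | C=C1CC[C@@H](O)[C@@]2(C)[C@H]1[C@H]3OC(C)(C)O[C@@]34[C@H](/C=C(/C)CC[C@H]2O[Si](C)(C)C(C)(C)C)OC(=O)[C@@H]4C | intermediate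
28 | C14 ketone | C=C1CCC(=O)[C@@]2(C)[C@H]1[C@H]3OC(C)(C)O[C@@]34[C@H](/C=C(/C)CC[C@H]2O[Si](C)(C)C(C)(C)C)OC(=O)[C@@H]4C | intermediate
29 | 14α-alcohol (14S), C2 OTBS, C8/C9 acetonide | C=C1CC[C@H](O)[C@@]2(C)[C@H]1[C@H]3OC(C)(C)O[C@@]34[C@H](/C=C(/C)CC[C@H]2O[Si](C)(C)C(C)(C)C)OC(=O)[C@@H]4C | intermediate
30 | 2,8,9,14-tetraol (all centres as in target) | C=C1CC[C@H](O)[C@@]2(C)[C@H]1[C@@H](O)[C@@]1(O)[C@H](/C=C(/C)CC[C@H]2O)OC(=O)[C@@H]1C | intermediate
31 | CNP0187723.2, (1S,2R,5Z,7S,8S,9R,10S,14S,17R)-2,9,14-triacetoxy-8-hydroxybriara-5,11(20)-dien-18,7-olide | C=C1CC[C@H](OC(C)=O)[C@@]2(C)[C@H]1[C@@H](OC(C)=O)[C@@]1(O)[C@H](/C=C(/C)CC[C@H]2OC(C)=O)OC(=O)[C@@H]1C | target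

**Totals**
Total step count: 19. Longest linear sequence: 18 steps (1 → 31 through steps 1, 2 and 4–19; geraniol joins at step 4).

**Three steps most likely to fail, with fallbacks**

Step 16 (transannular Ti(III) cyclization). The C1 radical can instead add to C6 of the C5=C6 alkene, the configuration at C1 is set only by the chair preference of a planar radical, and the 14-membered ring may not adopt the required fold. The fallback sets out from 23 and returns at 27. The Ti(III) epoxide–olefin cyclization (Cp2TiCl, THF) is run on the open-chain epoxide 23, where C5=C6 is a deactivated vinyl iodide, to form the cyclohexane first and give the monocyclic cyclohexanol F1. The vinyl group of F1 is then hydroborated with 9-BBN to the alkylborane F2, and an intramolecular B-alkyl Suzuki coupling closes the ten-membered ring to give 27.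

Step 5 (Felkin reduction setting C9). The facial bias rests on a rotamer argument at a fully substituted α-carbon and may favour the other epimer. The fallback sets out from 9 and returns at 10. If the reduction gives mainly the 9-epi alcohol F3, this is inverted by a Mitsunobu reaction (4-nitrobenzoic acid, PPh3, DIAD) to the (9R)-4-nitrobenzoate F4, and methanolysis (K2CO3, MeOH, 0 °C) gives 10.

Step 7 (alkynyllithium addition to the hindered spiro lactone). The carbonyl sits next to a quaternary spiro carbon and may resist addition or add twice. The fallback sets out from 12 and returns at 13. The lactone is opened with Me(MeO)N–AlMe2 (from MeNHOMe·HCl and AlMe3) to the hydroxy Weinreb amide F5. Its chelated tetrahedral adduct with 1-propynyllithium (2.2 equiv) releases ynone 13 on work-up.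

**Further compounds**
F1 | step 16 | monocyclic cyclohexanol from radical cyclization of 23 (ring A formed; 14β-OH, exocyclic methylene, vinyl and vinyl iodide intact) | C=C1CC[C@@H](O)[C@](C)([C@H](O[Si](C)(C)C(C)(C)C)C=C)[C@H]1[C@H]2OC(C)(C)O[C@@]23[C@H](/C=C(/C)I)OC(=O)[C@@H]3C
F2 | step 16 | C4 B-alkyl-9-BBN adduct of F1 | C=C1CC[C@@H](O)[C@](C)([C@H](O[Si](C)(C)C(C)(C)C)CCB2C3CCCC2CCC3)[C@H]1[C@H]4OC(C)(C)O[C@@]45[C@H](/C=C(/C)I)OC(=O)[C@@H]5C
F3 | step 5 | 9-epi-10 ((9S)-allylic alcohol) | CC(C)=CCC/C(C)=C/[C@H](O)[C@]1(O[Si](CC)(CC)CC)[C@@H](C)COC1=O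
F4 | step 5 | (9R)-4-nitrobenzoate of 10 | CC(C)=CCC/C(C)=C/[C@@H](OC(=O)c1ccc(cc1)[N+](=O)[O-])[C@]2(O[Si](CC)(CC)CC)[C@@H](C)COC2=O
F5 | step 7 | hydroxy Weinreb amide from 12 | CC(C)=CCC/C(C)=C/[C@H]1OC(C)(C)O[C@@]1([C@@H](C)CO)C(=O)N(C)OC
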